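The readings stem from a simulated flask for an exercise; scatter was added.

**The vessel.** Our closed, stirred vessel starts with substrate and partner only, and the alder flask is followed up to 5.00 h. We want its contents at 15 h.

| setting | alder | elm | flask |
|---|---|---|---|
| substrate | 0.050 M | 0.050 M | 0.050 M |
| partner | 0.20 M | 0.30 M | 0.200 M |
| remark | the very flask that is asked about, followed so far | run made earlier |  |
| time |  |  | 15 h |

- alder (time / h: target / %, side product / %): 0.250: 6.3, 0; 0.667: 11.2, 0; 1.33: 19.5, 0.9; 2.00: 25.3, 1.6; 2.50: 28.8, 3.8; 4.00: 37.2, 8.2; 5.00: 41.5, 9.1
- elm (time / h: target / %, side product / %): 0.333: 8.8, 0; 1.00: 22.7, 1.3; 1.50: 29.1, 2.9; 2.50: 38.9, 5.3; 4.00: 50.8, 9.0; 5.00: 55.3, 10.8; 6.00: 57.7, 12.5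

(scatter of a reading: 1 percentage point)

- percentages count the substrate that a species holds: one side product counts as two
- the analysis behind the earlier runs scatters by 1 percentage point, standard deviation

* concentration of target at 15 h, in M
* concentration of side product at 15 h, in M

**First hours.** Target appears at once, while side product still reads 0% at 0.667 h. We therefore take each side product to cost one target and one further substrate. Up to 2.50 h in alder, target is made at m = 0.147 h⁻¹ per unit of substrate.

**The middle.** From 2.50 h to 5.00 h, m reads 0.105 h⁻¹. Target is used at wP per unit of substrate, with P its fraction of the charge and w = 0.0516 h⁻¹. We reckon both rates as if proportional to substrate, so substrate cancels in their quotient, which still moves with m and P.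

**The end.** We let m keep falling at that pace, to 0.0457 h⁻¹ midway through the remaining stretch, and put P near 0.5. The making ratio G = m/(wP), target made over target used, is then 1.77. Substrate falls to 24.2%, a loss L of 25.2%. Side product gains 2L/(G+1) and target L(G−1)/(G+1), so we commit to 0.0243 M of target and 0.00683 M of side product.

**The forecast.** It gives 0.0255 M and 0.0065 M, starting from this: “Target appears at once, while side product shows a lag, so target feeds it.” Our target is lower and our side product higher.

**The flask.** It gives 0.0231 M of target and 0.00651 M of side product.

    substrate + partner ⇌ target (K = 15.0 M⁻¹, k = 0.0150 M⁻¹ min⁻¹)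
    substrate + partner ⇌ isomer of the product (K = 240 M⁻¹, k = 2.20 × 10⁻⁴ M⁻¹ min⁻¹)
    partner → decomposed reagent (k = 4.20 × 10⁻⁴ min⁻¹)
    substrate + target → side product (k = 0.0180 M⁻¹ min⁻¹)

**The ratio again.** At 6.50 h in the asked flask, target is made 2.65 times faster than it is used up, each step taken net. From 7.50 h to 15.0 h in the asked flask, the making ratio is 0.863, below our 1.77. Over the whole run it is 4.54 in the asked flask. In the neighbour flask with 0.030 M of substrate, target reaches 52.8% and side product 17.4%, which makes the whole-run ratio 7.07, above the 1.77 we reckoned for the late stretch of the asked flask.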